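**Assumption:** carbon labels C1–C20 follow gibberellane numbering, and α/β refer to the usual drawing (H-5 and H-9 are β). The target is the gibberellin numbered 98 in the A series and is called "the target gibberellin" below. tert-Butyl 4-oxobutanoate and D-proline are taken as purchasable. The route is a design that has not been run, and the sense of induction in steps 1 and 14 is assigned by analogy with the standard enamine models.

## Retrosynthetic overview

1. Ring A is closed last by C3–C4 alkylation of the 19,20-lactone enolate; the lactone and the C4–C5 bond come from a tethered Michael addition of a C20-O-propanoate onto a C5=C6–C7 enal.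
2. Key bond C10–C1: intermolecular Michael addition of the ring B/C/D β-keto ester 17 to acrolein 18 (fragment union, sets the C10 quaternary centre); the C2 oxygen follows by proline-catalysed α-aminoxylation.
3. Ring B comes from a Dieckmann closure of a ring C/D diester; ring D from a SmI2 ketyl–alkyne closure; the C8 quaternary centre from a Sakurai allylation.
4. Ring C comes from an enantioselective intermolecular Michael addition (aldehyde 1 + enone 2) followed by aldol condensation.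
5. Order of ring formation: C, D, B, lactone, A.

## Route

Step 1
Reactants: 1 tert-butyl 4-oxobutanoate; 2 but-3-en-2-one
Product: 3 tert-butyl (3S)-3-formyl-6-oxoheptanoate
Conditions: (S)-2-[methoxy(diphenyl)methyl]pyrrolidine (5 mol %), ethyl 3,4-dihydroxybenzoate (20 mol %), neat, 4 °C
Reagents that add atoms: none
Why: Enamine-catalysed intermolecular Michael addition in which the diphenylmethyl group shields one enamine face, so the new C9–C11 bond sets C9 (S), the centre from which all others are relayed.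

Step 2
Reactants: 3 tert-butyl (3S)-3-formyl-6-oxoheptanoate
Product: 4 tert-butyl 2-[(1S)-4-oxocyclohex-2-en-1-yl]acetate
Conditions: LiOH·H2O (0.2 equiv), i-PrOH, 23 °C
Reagents that add atoms: none
Why: Intramolecular aldol condensation of the methyl ketone onto the aldehyde closes ring C as the 4-substituted cyclohexenone faster than C9 can epimerise.

Step 3
Reactants: 4 tert-butyl 2-[(1S)-4-oxocyclohex-2-en-1-yl]acetate; 5 tert-butyl[(1-methoxyethenyl)oxy]dimethylsilane
Product: 6 methyl 2-[(1S,6S)-6-(2-tert-butoxy-2-oxoethyl)-3-(tert-butyldimethylsilyloxy)cyclohex-2-en-1-yl]acetate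
Conditions: LiClO4 (0.2 equiv), CH2Cl2, 23 °C
Reagents that add atoms: none
Why: Mukaiyama–Michael addition with silyl transfer puts the C6–C5 acetate unit on C8 and leaves a regiodefined C13 silyl enol ether; the new C8 centre (trans) is erased in step 4.

Step 4
Reactants: 6 methyl 2-[(1S,6S)-6-(2-tert-butoxy-2-oxoethyl)-3-(tert-butyldimethylsilyloxy)cyclohex-2-en-1-yl]acetate
Product: 7 methyl 2-[(6S)-6-(2-tert-butoxy-2-oxoethyl)-3-oxocyclohex-1-en-1-yl]acetate
Conditions: Pd(OAc)2 (1.05 equiv), MeCN, 23 °C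
Reagents that add atoms: none
Why: Saegusa–Ito dehydrogenation (palladium enolate, β-hydride elimination from C8) regenerates the enone, now carrying the acetate arm on C8, without touching C9.

Step 5
Reactants: 7 methyl 2-[(6S)-6-(2-tert-butoxy-2-oxoethyl)-3-oxocyclohex-1-en-1-yl]acetate; 8 trimethyl(prop-2-en-1-yl)silane
Product: 9 methyl 2-[(1R,2S)-2-(2-tert-butoxy-2-oxoethyl)-5-oxo-1-(prop-2-en-1-yl)cyclohexyl]acetate
Conditions: TiCl4 (1.1 equiv), CH2Cl2, −78 °C; then H2O
Reagents that add atoms: none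
Why: Hosomi–Sakurai conjugate allylation builds the C8 quaternary centre; A(1,2) strain holds the C9 arm pseudoaxial and the allylsilane adds axially to the opposite face, so allyl (future C15–C17) is trans to the C9 arm.

Step 6
Reactants: 9 methyl 2-[(1R,2S)-2-(2-tert-butoxy-2-oxoethyl)-5-oxo-1-(prop-2-en-1-yl)cyclohexyl]acetate
Product: 10 methyl 2-[(7R,8S)-8-(2-tert-butoxy-2-oxoethyl)-7-(prop-2-en-1-yl)-1,4-dioxaspiro[4.5]decan-7-yl]acetate
Conditions: (Me3SiOCH2)2, Me3SiOTf (5 mol %), CH2Cl2, −78 → −20 °C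
Reagents that add atoms: 1,2-bis(trimethylsilyloxy)ethane C[Si](C)(C)OCCO[Si](C)(C)C
Why: Noyori ketalisation masks the C13 ketone so that the aldehyde made next cannot undergo an intramolecular aldol reaction with it.

Step 7
Reactants: 10 methyl 2-[(7R,8S)-8-(2-tert-butoxy-2-oxoethyl)-7-(prop-2-en-1-yl)-1,4-dioxaspiro[4.5]decan-7-yl]acetate
Product: 12 methyl 2-[(7R,8S)-8-(2-tert-butoxy-2-oxoethyl)-7-(2-oxoethyl)-1,4-dioxaspiro[4.5]decan-7-yl]acetate, via ozonide 11 (not isolated)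
Conditions: O3, CH2Cl2, −78 °C; then PPh3, −78 → 23 °C
Reagents that add atoms: ozone [O-][O+]=O
Why: Ozonolysis of the only alkene with reductive work-up gives the C16 aldehyde and leaves all stereocentres untouched.

Step 8
Reactants: 12 methyl 2-[(7R,8S)-8-(2-tert-butoxy-2-oxoethyl)-7-(2-oxoethyl)-1,4-dioxaspiro[4.5]decan-7-yl]acetate
Product: 13 methyl 2-[(7R,8S)-8-(2-tert-butoxy-2-oxoethyl)-7-(prop-2-yn-1-yl)-1,4-dioxaspiro[4.5]decan-7-yl]acetate
Conditions: dimethyl (1-diazo-2-oxopropyl)phosphonate, K2CO3, MeOH, 0 → 23 °C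
Reagents that add atoms: dimethyl (1-diazo-2-oxopropyl)phosphonate CC(=O)C(=[N+]=[N-])P(=O)(OC)OC
Why: Ohira–Bestmann (Seyferth–Gilbert) homologation turns the aldehyde into the terminal alkyne C16≡C17 under base mild enough for both esters.

Step 9
Reactants: 13 methyl 2-[(7R,8S)-8-(2-tert-butoxy-2-oxoethyl)-7-(prop-2-yn-1-yl)-1,4-dioxaspiro[4.5]decan-7-yl]acetate
Product: 14 methyl 2-[(1R,2S)-2-(2-tert-butoxy-2-oxoethyl)-5-oxo-1-(prop-2-yn-1-yl)cyclohexyl]acetate
Conditions: 1 M HCl, THF, 23 °C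
Reagents that add atoms: water O
Why: Acid-catalysed ketal hydrolysis frees the C13 ketone while the tert-butyl ester and the alkyne survive dilute aqueous acid.

Step 10
Reactants: 14 methyl 2-[(1R,2S)-2-(2-tert-butoxy-2-oxoethyl)-5-oxo-1-(prop-2-yn-1-yl)cyclohexyl]acetate
Product: 15 methyl 2-[(1R,2S,5S)-2-(2-tert-butoxy-2-oxoethyl)-5-hydroxy-6-methylidenebicyclo[3.2.1]octan-1-yl]acetate
Conditions: SmI2 (2.5 equiv), HMPA, t-BuOH, THF, 0 °C
Reagents that add atoms: none
Why: Ketyl–alkyne radical cyclisation (5-exo-dig) forms C13–C16 and closes ring D with the 16-methylidene group; the C13 configuration is fixed by the bridge from C8.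

Step 11
Reactants: 15 methyl 2-[(1R,2S,5S)-2-(2-tert-butoxy-2-oxoethyl)-5-hydroxy-6-methylidenebicyclo[3.2.1]octan-1-yl]acetate
Product: 16 methyl 2-[(1R,2S,5S)-2-(2-tert-butoxy-2-oxoethyl)-5-(tert-butyldimethylsilyloxy)-6-methylidenebicyclo[3.2.1]octan-1-yl]acetate
Conditions: t-BuMe2SiOTf, 2,6-lutidine, CH2Cl2, 0 → 23 °C
Reagents that add atoms: tert-butyldimethylsilyl trifluoromethanesulfonate CC(C)(C)[Si](C)(C)OS(=O)(=O)C(F)(F)F
Why: Silylation protects the tertiary bridgehead alcohol against the strong bases used later.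

Step 12
Reactants: 16 methyl 2-[(1R,2S,5S)-2-(2-tert-butoxy-2-oxoethyl)-5-(tert-butyldimethylsilyloxy)-6-methylidenebicyclo[3.2.1]octan-1-yl]acetate
Product: 17 ring B/C/D β-keto ester (C5 ketone; tert-butyl ester on C10; 13-OTBS; 16-methylidene; B/C cis-fused with H-9 β)
Conditions: KOt-Bu (1.5 equiv), THF, 0 → 23 °C; then cold 1 M HCl
Reagents that add atoms: none
Why: Dieckmann condensation closes ring B; only the less hindered C10 methylene is enolised and only the methyl ester is a good acyl acceptor, so the ketone ends at C5 and the tert-butyl ester on C10, with the cis fusion fixed by C8 and C9.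

Step 13
Reactants: 17 ring B/C/D β-keto ester; 18 prop-2-enal
Product: 19 10β-(3-oxopropyl)-10α-(tert-butoxycarbonyl) ketone (C10 quaternary)
Conditions: Et3N (0.2 equiv), CH2Cl2, −20 → 0 °C
Reagents that add atoms: none
Why: Key intermolecular Michael addition joining the tricycle to the C1–C3 fragment; acrolein attacks the convex face of the enolate anti to the C9–C11 bond, so the arm is β (cis to H-9) and the ester (future C20) α.

Step 14
Reactants: 19 10β-(3-oxopropyl)-10α-(tert-butoxycarbonyl) ketone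
Product: 21 (2S)-2-anilinooxy-3-hydroxypropyl keto ester, via aminooxy aldehyde 20 (not isolated)
Conditions: PhNO (1.1 equiv, slow addition), D-proline (20 mol %), CHCl3, 4 °C; then NaBH4 (0.5 equiv), EtOH, −20 °C
Reagents that add atoms: nitrosobenzene O=Nc1ccccc1
Why: Proline-catalysed enamine α-aminoxylation in which the carboxylic acid of D-proline directs O-attack to one enamine face and sets C2 (S, the future 2β-oxygen); the aldehyde is reduced in situ while the hindered C5 ketone survives.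

Step 15
Reactants: 21 (2S)-2-anilinooxy-3-hydroxypropyl keto ester
Product: 22 (2S)-2,3-dihydroxypropyl keto ester
Conditions: Zn dust, AcOH–THF, 23 °C
Reagents that add atoms: none
Why: Reductive N–O cleavage releases the C2 hydroxyl with retention because no bond to C2 is broken; the tert-butyl ester resists lactonisation.

Step 16
Reactants: 22 (2S)-2,3-dihydroxypropyl keto ester
Product: 23 2,3-bis-O-TBS keto ester
Conditions: t-BuMe2SiCl (3 equiv), imidazole, DMAP (cat.), DMF, 35 °C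
Reagents that add atoms: tert-butyl(chloro)dimethylsilane CC(C)(C)[Si](C)(C)Cl
Why: Exhaustive silylation protects both chain hydroxyls as ethers that tolerate enolate and hydride chemistry.

Step 17
Reactants: 23 2,3-bis-O-TBS keto ester
Product: 25 6-[(Z)-hydroxymethylidene] ketone, via lithium enolate 24 (not isolated)
Conditions: LiN(i-Pr)2 (1.3 equiv), THF, −78 °C; then HCO2CH2CF3, −78 → 0 °C; then cold 0.5 M HCl
Reagents that add atoms: 2,2,2-trifluoroethyl formate O=COCC(F)(F)F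
Why: C6 is the only enolisable position (C10 is quaternary), so kinetic enolate formation and Claisen-type formylation introduce C7 regiospecifically.

Step 18
Reactants: 25 6-[(Z)-hydroxymethylidene] ketone
Product: 26 6-[(E)-isopropoxymethylidene] ketone
Conditions: i-PrI, K2CO3, acetone, 56 °C
Reagents that add atoms: 2-iodopropane CC(C)I
Why: O-alkylation of the vinylogous acid gives the vinylogous ester needed for reductive 1,3-carbonyl transposition.

Step 19
Reactants: 26 6-[(E)-isopropoxymethylidene] ketone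
Product: 28 20-hydroxy-5-en-7-al (C5=C6 enal; C10 bears CH2OH α), via allylic diol 27 (not isolated)
Conditions: LiAlH4 (4 equiv), THF, 0 → 40 °C; aqueous KNaC4H4O6 work-up; then PPTS (cat.), acetone–H2O, 23 °C
Reagents that add atoms: water O
Why: Hydride 1,2-reduction of the vinylogous ester and reduction of the tert-butyl ester to the C20 carbinol, then acid-promoted allylic transposition and hydrolysis (Stork–Danheiser type), give the C5=C6 enal without touching C8, C9 or C10.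

Step 20
Reactants: 28 20-hydroxy-5-en-7-al
Product: 29 20-O-propanoate of the enal
Conditions: (EtCO)2O, Et3N, DMAP (cat.), CH2Cl2, 0 → 23 °C
Reagents that add atoms: propanoic anhydride CCC(=O)OC(=O)CC
Why: DMAP-catalysed acylation of the only free hydroxyl installs the propanoate that carries C4, C18 and C19.

Step 21
Reactants: 29 20-O-propanoate of the enal
Product: 30 19,20-δ-lactone 7-aldehyde (H-5 β; 6β-CHO; C4 secondary)
Conditions: KN(SiMe3)2 (1.1 equiv), THF, −78 → −30 °C; then AcOH; then DBU (cat.), CH2Cl2, 23 °C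
Reagents that add atoms: none
Why: Intramolecular Michael addition (6-exo-trig) of the ester enolate to the enal forms C4–C5 and the δ-lactone; the tether hangs from the α-oriented C20, so C4 is delivered to the α face of C5 (H-5 β), and base equilibration puts the C6 formyl group β, trans to C4.

Step 22
Reactants: 30 19,20-δ-lactone 7-aldehyde
Product: 31 3-hydroxy lactone aldehyde
Conditions: HF·pyridine, pyridine, THF, 0 °C
Reagents that add atoms: none
Why: Buffered fluoride cleaves the unhindered primary silyl ether much faster than the secondary and tertiary ones.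

Step 23
Reactants: 31 3-hydroxy lactone aldehyde
Product: 32 3-O-tosyl lactone aldehyde
Conditions: TsCl, Et3N, DMAP (cat.), CH2Cl2, 0 → 23 °C
Reagents that add atoms: 4-methylbenzenesulfonyl chloride Cc1ccc(cc1)S(Cl)(=O)=O
Why: Sulfonylation turns the primary C3 hydroxyl into the leaving group for ring A closure.

Step 24
Reactants: 32 3-O-tosyl lactone aldehyde
Product: 33 3-O-tosyl lactone 7-carboxylic acid
Conditions: NaClO2, NaH2PO4, 2-methylbut-2-ene, t-BuOH–H2O, 23 °C
Reagents that add atoms: sodium chlorite [Na+].[O-]Cl=O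
Why: Pinnick oxidation gives the C7 acid without epimerising C6; as a carboxylate, C6 is far less acidic than the lactone α-position in the next step.

Step 25
Reactants: 33 3-O-tosyl lactone 7-carboxylic acid
Product: 34 2,13-bis-O-TBS ether of the target gibberellin (ring A closed)
Conditions: LiN(i-Pr)2 (2.2 equiv), THF–HMPA, −78 → 0 °C; then 1 M HCl to pH 3
Reagents that add atoms: none
Why: Intramolecular SN2 alkylation of the lactone enolate (formed beside the lithium carboxylate) by the C3 tosylate closes ring A (6-exo-tet) and creates the C4 quaternary centre; the bridged bicyclo[3.3.1] geometry allows only bonding on the face of the C1 arm, so C18 is β and C19 α.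

Step 26
Reactants: 34 2,13-bis-O-TBS ether of the target gibberellin
Product: 35 the target gibberellin (2β,13-dihydroxy-16-methylidene C20 gibberellin 7-oic acid 19,20-lactone)
Conditions: Bu4NF (6 equiv), THF, 50 °C; then 1 M HCl to pH 3
Reagents that add atoms: none
Why: Fluoride desilylation frees the 2β and 13 hydroxyls; the 2β-alkoxide is trans to C19 and cannot translactonise, and the brief pH 3 work-up spares the 13-hydroxy-16-ene unit.

## Compound list

1 | tert-butyl 4-oxobutanoate | O=CCCC(=O)OC(C)(C)C | starting material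
2 | but-3-en-2-one (methyl vinyl ketone) | C=CC(C)=O | starting material
3 | tert-butyl (3S)-3-formyl-6-oxoheptanoate | O=C[C@H](CC(=O)OC(C)(C)C)CCC(C)=O | intermediate
4 | tert-butyl 2-[(1S)-4-oxocyclohex-2-en-1-yl]acetate | CC(C)(C)OC(=O)C[C@H]1C=CC(=O)CC1 | intermediate
5 | tert-butyl[(1-methoxyethenyl)oxy]dimethylsilane | C=C(OC)O[Si](C)(C)C(C)(C)C | starting material
6 | methyl 2-[(1S,6S)-6-(2-tert-butoxy-2-oxoethyl)-3-(tert-butyldimethylsilyloxy)cyclohex-2-en-1-yl]acetate (trans) | CC(C)(C)OC(=O)C[C@@H]1CCC(O[Si](C)(C)C(C)(C)C)=C[C@H]1CC(=O)OC | intermediate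
7 | methyl 2-[(6S)-6-(2-tert-butoxy-2-oxoethyl)-3-oxocyclohex-1-en-1-yl]acetate | COC(=O)CC1=CC(=O)CC[C@H]1CC(=O)OC(C)(C)C | intermediate
8 | trimethyl(prop-2-en-1-yl)silane | C=CC[Si](C)(C)C | starting material
9 | methyl 2-[(1R,2S)-2-(2-tert-butoxy-2-oxoethyl)-5-oxo-1-(prop-2-en-1-yl)cyclohexyl]acetate | C=CC[C@]1(CC(=O)OC)CC(=O)CC[C@H]1CC(=O)OC(C)(C)C | intermediate
10 | methyl 2-[(7R,8S)-8-(2-tert-butoxy-2-oxoethyl)-7-(prop-2-en-1-yl)-1,4-dioxaspiro[4.5]decan-7-yl]acetate | C=CC[C@]1(CC(=O)OC)CC2(CC[C@H]1CC(=O)OC(C)(C)C)OCCO2 | intermediate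
11 | secondary ozonide (1,2,4-trioxolane) of 10, mixture at the trioxolane carbon | O1OC(C[C@]2(CC(=O)OC)CC3(CC[C@H]2CC(=O)OC(C)(C)C)OCCO3)OC1 | intermediate
12 | methyl 2-[(7R,8S)-8-(2-tert-butoxy-2-oxoethyl)-7-(2-oxoethyl)-1,4-dioxaspiro[4.5]decan-7-yl]acetate | O=CC[C@]1(CC(=O)OC)CC2(CC[C@H]1CC(=O)OC(C)(C)C)OCCO2 | intermediate
13 | methyl 2-[(7R,8S)-8-(2-tert-butoxy-2-oxoethyl)-7-(prop-2-yn-1-yl)-1,4-dioxaspiro[4.5]decan-7-yl]acetate | C#CC[C@]1(CC(=O)OC)CC2(CC[C@H]1CC(=O)OC(C)(C)C)OCCO2 | intermediate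
14 | methyl 2-[(1R,2S)-2-(2-tert-butoxy-2-oxoethyl)-5-oxo-1-(prop-2-yn-1-yl)cyclohexyl]acetate | C#CC[C@]1(CC(=O)OC)CC(=O)CC[C@H]1CC(=O)OC(C)(C)C | intermediate
15 | methyl 2-[(1R,2S,5S)-2-(2-tert-butoxy-2-oxoethyl)-5-hydroxy-6-methylidenebicyclo[3.2.1]octan-1-yl]acetate | C=C1C[C@]2(CC(=O)OC)C[C@@]1(O)CC[C@H]2CC(=O)OC(C)(C)C | intermediate
16 | methyl 2-[(1R,2S,5S)-2-(2-tert-butoxy-2-oxoethyl)-5-(tert-butyldimethylsilyloxy)-6-methylidenebicyclo[3.2.1]octan-1-yl]acetate | C=C1C[C@]2(CC(=O)OC)C[C@@]1(O[Si](C)(C)C(C)(C)C)CC[C@H]2CC(=O)OC(C)(C)C | intermediate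
17 | ring B/C/D β-keto ester: ring B cyclopentanone (C5 ketone) cis-fused at C8–C9 to the bicyclo[3.2.1]octane, tert-butyl ester on C10 (enolisable, drawn β), 13-OTBS, 16-methylidene, H-9 β | C=C1C[C@]23C[C@@]1(O[Si](C)(C)C(C)(C)C)CC[C@H]2[C@H](C(=O)OC(C)(C)C)C(=O)C3 | intermediate
18 | prop-2-enal (acrolein) | C=CC=O | starting material
19 | 17 with quaternary C10: 10β-(3-oxopropyl), 10α-CO2t-Bu | C=C1C[C@]23C[C@@]1(O[Si](C)(C)C(C)(C)C)CC[C@H]2[C@@](CCC=O)(C(=O)OC(C)(C)C)C(=O)C3 | intermediate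
20 | (2S)-2-(anilinooxy) aldehyde of 19 | C=C1C[C@]23C[C@@]1(O[Si](C)(C)C(C)(C)C)CC[C@H]2[C@@](C[C@H](ONc4ccccc4)C=O)(C(=O)OC(C)(C)C)C(=O)C3 | intermediate
21 | 10β-[(2S)-2-(anilinooxy)-3-hydroxypropyl] keto ester | C=C1C[C@]23C[C@@]1(O[Si](C)(C)C(C)(C)C)CC[C@H]2[C@@](C[C@H](ONc4ccccc4)CO)(C(=O)OC(C)(C)C)C(=O)C3 | intermediate
22 | 10β-[(2S)-2,3-dihydroxypropyl] keto ester | C=C1C[C@]23C[C@@]1(O[Si](C)(C)C(C)(C)C)CC[C@H]2[C@@](C[C@H](O)CO)(C(=O)OC(C)(C)C)C(=O)C3 | intermediate
23 | 10β-[(2S)-2,3-bis(tert-butyldimethylsilyloxy)propyl] keto ester | C=C1C[C@]23C[C@@]1(O[Si](C)(C)C(C)(C)C)CC[C@H]2[C@@](C[C@H](O[Si](C)(C)C(C)(C)C)CO[Si](C)(C)C(C)(C)C)(C(=O)OC(C)(C)C)C(=O)C3 | intermediate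
24 | lithium C5–C6 enolate of 23 | C=C1C[C@]23C[C@@]1(O[Si](C)(C)C(C)(C)C)CC[C@H]2[C@@](C[C@H](O[Si](C)(C)C(C)(C)C)CO[Si](C)(C)C(C)(C)C)(C(=O)OC(C)(C)C)C(O[Li])=C3 | intermediate
25 | 6-[(Z)-hydroxymethylidene] ketone (C7 installed) | C=C1C[C@]23C[C@@]1(O[Si](C)(C)C(C)(C)C)CC[C@H]2[C@@](C[C@H](O[Si](C)(C)C(C)(C)C)CO[Si](C)(C)C(C)(C)C)(C(=O)OC(C)(C)C)C(=O)/C3=C\O | intermediate
26 | 6-[(E)-isopropoxymethylidene] ketone | C=C1C[C@]23C[C@@]1(O[Si](C)(C)C(C)(C)C)CC[C@H]2[C@@](C[C@H](O[Si](C)(C)C(C)(C)C)CO[Si](C)(C)C(C)(C)C)(C(=O)OC(C)(C)C)C(=O)/C3=C/OC(C)C | intermediate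
27 | 5,20-diol carrying the 6-(isopropoxymethylidene) group (C5 epimers) | C=C1C[C@]23C[C@@]1(O[Si](C)(C)C(C)(C)C)CC[C@H]2[C@@](C[C@H](O[Si](C)(C)C(C)(C)C)CO[Si](C)(C)C(C)(C)C)(CO)C(O)/C3=C/OC(C)C | intermediate
28 | 20-hydroxy-5-en-7-al: ring B cyclopentene carbaldehyde, C10 bears CH2OH (α) and the silylated C1–C3 arm (β) | C=C1C[C@]23C[C@@]1(O[Si](C)(C)C(C)(C)C)CC[C@H]2[C@@](C[C@H](O[Si](C)(C)C(C)(C)C)CO[Si](C)(C)C(C)(C)C)(CO)C=C3C=O | intermediate
29 | 20-O-propanoate of 28 | C=C1C[C@]23C[C@@]1(O[Si](C)(C)C(C)(C)C)CC[C@H]2[C@@](C[C@H](O[Si](C)(C)C(C)(C)C)CO[Si](C)(C)C(C)(C)C)(COC(=O)CC)C=C3C=O | intermediate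
30 | 19,20-δ-lactone 7-aldehyde: H-5 β, 6β-CHO, C4 secondary (either C4 epimer serves; drawn with 18-methyl β) | C=C1C[C@]23C[C@@]1(O[Si](C)(C)C(C)(C)C)CC[C@H]2[C@@]4(C[C@H](O[Si](C)(C)C(C)(C)C)CO[Si](C)(C)C(C)(C)C)COC(=O)[C@@H](C)[C@H]4[C@@H]3C=O | intermediate
31 | 3-hydroxy lactone aldehyde (primary silyl ether removed) | C=C1C[C@]23C[C@@]1(O[Si](C)(C)C(C)(C)C)CC[C@H]2[C@@]4(C[C@H](O[Si](C)(C)C(C)(C)C)CO)COC(=O)[C@@H](C)[C@H]4[C@@H]3C=O | intermediate
32 | 3-O-tosyl lactone aldehyde | C=C1C[C@]23C[C@@]1(O[Si](C)(C)C(C)(C)C)CC[C@H]2[C@@]4(C[C@H](O[Si](C)(C)C(C)(C)C)COS(=O)(=O)c5ccc(C)cc5)COC(=O)[C@@H](C)[C@H]4[C@@H]3C=O | intermediate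
33 | 3-O-tosyl lactone 7-carboxylic acid | C=C1C[C@]23C[C@@]1(O[Si](C)(C)C(C)(C)C)CC[C@H]2[C@@]4(C[C@H](O[Si](C)(C)C(C)(C)C)COS(=O)(=O)c5ccc(C)cc5)COC(=O)[C@@H](C)[C@H]4[C@@H]3C(=O)O | intermediate
34 | 2,13-bis-O-(tert-butyldimethylsilyl) ether of the target gibberellin | C=C1C[C@]23C[C@@]1(O[Si](C)(C)C(C)(C)C)CC[C@H]2[C@]12COC(=O)[C@](C)(C[C@@H](O[Si](C)(C)C(C)(C)C)C1)[C@H]2[C@@H]3C(=O)O | intermediate
35 | the target gibberellin: 2β,13-dihydroxy-16-methylidene C20 gibberellin 7-oic acid 19,20-lactone (H-5 β, H-9 β, 6β-CO2H, 18-methyl β; number 98 of the gibberellin A series) | C=C1C[C@]23C[C@@]1(O)CC[C@H]2[C@]12COC(=O)[C@](C)(C[C@@H](O)C1)[C@H]2[C@@H]3C(=O)O | target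

## Step count and risks

Total steps: 26. Longest linear sequence: 26 steps (1/2 to 35; all other carbon inputs are purchased).

**Step 25 (ring A closure by dianion alkylation).** The C4 enolate must form beside a carboxylate and build a quaternary centre. The fallback removes the acidity at C6 altogether. It sets out from 32: NaBH4 in MeOH at −20 °C reduces the aldehyde to the 7-alcohol F1. Et3SiCl and imidazole give the 7-O-triethylsilyl ether F2. LiN(i-Pr)2 (1.2 equiv) in THF–HMPA then closes ring A from the only enolisable site to give the tetracyclic 7-O-triethylsilyl ether F3. PPTS in MeOH removes only the primary triethylsilyl group to give the tetracyclic 7-alcohol F4. PhI(OAc)2 with catalytic TEMPO in MeCN–H2O oxidises F4 to the acid, rejoining the route at 34.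

**Step 21 (tethered Michael addition of a simple ester enolate).** The fallback replaces the kinetic enolate by a stabilised carbanion that adds under catalytic base. It sets out from 28: esterification with 2-(phenylsulfonyl)propanoic acid (DCC, DMAP) gives the 20-O-[2-(phenylsulfonyl)propanoate] F5. Cs2CO3 (0.2 equiv) in MeCN effects the 6-exo Michael addition to the 4-phenylsulfonyl lactone aldehyde F6. Aluminium amalgam Al(Hg) in THF–H2O removes the sulfone, rejoining the route at 30.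

**Step 10 (ketyl–alkyne closure of the bridged ring D).** The fallback closes ring D by a pinacol coupling and adds C17 afterwards. It sets out from 12: 1 M HCl in THF removes the ketal to give the keto aldehyde F7. SmI2 (2.2 equiv) with t-BuOH in THF at −78 °C couples the two carbonyls to the cis-13,16-diol F8. Dess–Martin periodinane oxidises the secondary carbinol to the 13-hydroxy-16-ketone F9. Ph3P=CH2 (3 equiv, from Ph3PCH3Br and KOt-Bu) in THF methylenates the ketone, rejoining the route at 15.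

## Further compounds

F1 | step 25 | 7-alcohol from 32 (C7 is CH2OH) | C=C1C[C@]23C[C@@]1(O[Si](C)(C)C(C)(C)C)CC[C@H]2[C@@]4(C[C@H](O[Si](C)(C)C(C)(C)C)COS(=O)(=O)c5ccc(C)cc5)COC(=O)[C@@H](C)[C@H]4[C@@H]3CO
F2 | step 25 | 7-O-triethylsilyl ether of F1 | C=C1C[C@]23C[C@@]1(O[Si](C)(C)C(C)(C)C)CC[C@H]2[C@@]4(C[C@H](O[Si](C)(C)C(C)(C)C)COS(=O)(=O)c5ccc(C)cc5)COC(=O)[C@@H](C)[C@H]4[C@@H]3CO[Si](CC)(CC)CC
F3 | step 25 | tetracyclic 7-O-triethylsilyl ether (ring A closed; 2,13-bis-OTBS) | C=C1C[C@]23C[C@@]1(O[Si](C)(C)C(C)(C)C)CC[C@H]2[C@]12COC(=O)[C@](C)(C[C@@H](O[Si](C)(C)C(C)(C)C)C1)[C@H]2[C@@H]3CO[Si](CC)(CC)CC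
F4 | step 25 | tetracyclic 7-alcohol (2,13-bis-OTBS) | C=C1C[C@]23C[C@@]1(O[Si](C)(C)C(C)(C)C)CC[C@H]2[C@]12COC(=O)[C@](C)(C[C@@H](O[Si](C)(C)C(C)(C)C)C1)[C@H]2[C@@H]3CO
F5 | step 21 | 20-O-[2-(phenylsulfonyl)propanoate] of 28 (mixture at the sulfonyl carbon) | C=C1C[C@]23C[C@@]1(O[Si](C)(C)C(C)(C)C)CC[C@H]2[C@@](C[C@H](O[Si](C)(C)C(C)(C)C)CO[Si](C)(C)C(C)(C)C)(COC(=O)C(C)S(=O)(=O)c4ccccc4)C=C3C=O
F6 | step 21 | 4-phenylsulfonyl 19,20-lactone 7-aldehyde (mixture at C4) | C=C1C[C@]23C[C@@]1(O[Si](C)(C)C(C)(C)C)CC[C@H]2[C@@]4(C[C@H](O[Si](C)(C)C(C)(C)C)CO[Si](C)(C)C(C)(C)C)COC(=O)C(C)(S(=O)(=O)c5ccccc5)[C@H]4[C@@H]3C=O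
F7 | step 10 | methyl 2-[(1R,2S)-2-(2-tert-butoxy-2-oxoethyl)-5-oxo-1-(2-oxoethyl)cyclohexyl]acetate | O=CC[C@]1(CC(=O)OC)CC(=O)CC[C@H]1CC(=O)OC(C)(C)C
F8 | step 10 | cis-13,16-diol of the bicyclo[3.2.1]octane diester | O[C@@H]1C[C@]2(CC(=O)OC)C[C@@]1(O)CC[C@H]2CC(=O)OC(C)(C)C
F9 | step 10 | 13-hydroxy-16-oxo bicyclo[3.2.1]octane diester | O=C1C[C@]2(CC(=O)OC)C[C@@]1(O)CC[C@H]2CC(=O)OC(C)(C)C
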